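**Assumption:** atoms carry germacrane numbers (C1–C15) throughout; "ring-cis" at C1=C10 means C2 and C9 on the same side, as the target SMILES encodes. The route is a paper design and none of it has been run.

## Retrosynthetic overview

1. Target 26 ⇐ diol 20 (O8–H and O9–H free, C14 masked as a dioxolane): acylate O8, acetylate O9, unmask with acid.
2. 20 ⇐ bromolactone enal 17 in one flask: the C6–C7 bond closes the ten-membered ring, then an O8→O6 acyl shift makes the 6,12-lactone while the temporary 8,12-lactone opens.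
3. 17 ⇐ α-hydroxy aldehyde 11 + C4 reagent 14: C7–C8 bond, C8 set by chelation; the temporary 8,12-lactone is the first ring and protects O8.
4. 11 ⇐ alkenyl iodide 6 + diethyl oxalate (C9–C10 bond); a CBS reduction sets C9.
5. 6 ⇐ geranyl acetate 1 (ozonolysis, Wittig, α-iodination; the iodide geometry becomes the C1=C10 geometry). Ring order: 8,12-lactone (relay), then carbocycle and 6,12-lactone together.

## Route

Step 1
Reactants: 1 geranyl acetate
Product: 2 (E)-6-acetoxy-4-methylhex-4-enal
Conditions: O3 (1.0 equiv), CH2Cl2, −78 °C; then Me2S, −78 → 20 °C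
Reagents that add atoms: ozone, [O-][O+]=O
Why: Chemoselective ozonolysis, because the terminal trisubstituted alkene is far more electron-rich than the alkene deactivated by the allylic acetate, and Me2S reduces the ozonide to the aldehyde.

Step 2
Reactants: 2 (E)-6-acetoxy-4-methylhex-4-enal; 3 (triphenylphosphoranylidene)acetaldehyde
Product: 4 (2E,6E)-8-acetoxy-6-methylocta-2,6-dienal
Conditions: toluene, 80 °C
Reagents that add atoms: (triphenylphosphoranylidene)acetaldehyde 3, O=CC=P(c1ccccc1)(c1ccccc1)c1ccccc1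
Why: Wittig olefination with the stabilised formylmethylene ylide gives the (E)-enal and adds C10 and C14.

Step 3
Reactants: 4 (2E,6E)-8-acetoxy-6-methylocta-2,6-dienal
Product: 5 (2Z,6E)-8-acetoxy-2-iodo-6-methylocta-2,6-dienal
Conditions: I2, K2CO3, 4-(dimethylamino)pyridine (0.2 equiv), THF/H2O (1:1), 20 °C
Reagents that add atoms: iodine, II
Why: α-Iodination of the enal by amine addition, iodination and elimination (Morita–Baylis–Hillman-type mechanism) gives the (Z)-iodide with C2 trans to the carbonyl carbon C14, which is the ring-cis C1=C10 geometry of the target.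

Step 4
Reactants: 5 (2Z,6E)-8-acetoxy-2-iodo-6-methylocta-2,6-dienal
Product: 6 (2E,6Z)-7-(1,3-dioxolan-2-yl)-7-iodo-3-methylhepta-2,6-dien-1-yl acetate
Conditions: 1,2-bis(trimethylsilyloxy)ethane, Me3SiOTf (5 mol %), CH2Cl2, −78 → −20 °C
Reagents that add atoms: 1,2-bis(trimethylsilyloxy)ethane, C[Si](C)(C)OCCO[Si](C)(C)C
Why: Noyori acetalisation masks C14 as a dioxolane under aprotic conditions that leave the vinyl iodide and the acetate untouched.

Step 5
Reactants: 6 (2E,6Z)-7-(1,3-dioxolan-2-yl)-7-iodo-3-methylhepta-2,6-dien-1-yl acetate; 7 diethyl oxalate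
Product: 9 ethyl (3Z,7E)-9-acetoxy-3-(1,3-dioxolan-2-yl)-7-methyl-2-oxonona-3,7-dienoate, via alkenylmagnesium chloride 8 (not isolated)
Conditions: i-PrMgCl·LiCl (1.1 equiv), THF, −40 °C; then added to 7 (3 equiv), THF, −78 °C; aq. NH4Cl
Reagents that add atoms: diethyl oxalate 7, CCOC(=O)C(=O)OCC
Why: Iodine–magnesium exchange proceeds with retention of alkene geometry and tolerates the acetate at −40 °C, and acylation of the alkenylmagnesium by excess oxalate stops at the α-keto ester, forming the C9–C10 bond.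

Step 6
Reactants: 9 ethyl (3Z,7E)-9-acetoxy-3-(1,3-dioxolan-2-yl)-7-methyl-2-oxonona-3,7-dienoate
Product: 10 ethyl (2S,3E,7E)-9-acetoxy-3-(1,3-dioxolan-2-yl)-2-hydroxy-7-methylnona-3,7-dienoate
Conditions: 1-methyl-3,3-diphenyltetrahydro-1H,3H-pyrrolo[1,2-c][1,3,2]oxazaborole (0.2 equiv, the enantiomer that gives the required C9 configuration), catecholborane, toluene, −78 °C
Reagents that add atoms: none
Why: Corey–Bakshi–Shibata reduction, with the branched alkenyl group acting as the large substituent, delivers hydride to one face of the ketone and sets C9 as (S).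

Step 7
Reactants: 10 ethyl (2S,3E,7E)-9-acetoxy-3-(1,3-dioxolan-2-yl)-2-hydroxy-7-methylnona-3,7-dienoate
Product: 11 (2S,3E,7E)-3-(1,3-dioxolan-2-yl)-2,9-dihydroxy-7-methylnona-3,7-dienal
Conditions: i-Bu2AlH (3.3 equiv), CH2Cl2, −78 °C; MeOH, then aq. KNaC4H4O6; used crude
Reagents that add atoms: none
Why: Partial reduction with i-Bu2AlH stops at the aluminium hemiacetal chelated by the neighbouring alkoxide, so work-up gives the α-hydroxy aldehyde, and the acetate is cleaved to the C6 alcohol in the same flask.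

Step 8
Reactants: 12 methyl 2-(bromomethyl)acrylate
Product: 13 methyl 2,3-dibromo-2-(bromomethyl)propanoate
Conditions: Br2, CH2Cl2, 0 °C
Reagents that add atoms: bromine, BrBr
Why: Electrophilic addition of bromine to the acrylate double bond.

Step 9
Reactants: 13 methyl 2,3-dibromo-2-(bromomethyl)propanoate
Product: 14 methyl (Z)-3-bromo-2-(bromomethyl)acrylate
Conditions: i-Pr2NEt, CH2Cl2, 0 → 20 °C
Reagents that add atoms: none
Why: E2 dehydrobromination of the α-bromo ester can only give this vinyl bromide (both CH2Br groups are equivalent), and its E/Z ratio does not matter because the allylmetal made from it equilibrates.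

Step 10
Reactants: 11 (2S,3E,7E)-3-(1,3-dioxolan-2-yl)-2,9-dihydroxy-7-methylnona-3,7-dienal; 14 methyl (Z)-3-bromo-2-(bromomethyl)acrylate
Product: 16 (5R)-4-bromo-5-[(1S,2E,6E)-2-(1,3-dioxolan-2-yl)-1,8-dihydroxy-6-methylocta-2,6-dien-1-yl]-3-methylideneoxolan-2-one (both C4 epimers), via open-chain hydroxy ester 15 (not isolated)
Conditions: In powder (0.9 equiv), 14 (1.3 equiv), THF/H2O (1:1), NaHCO3 buffer, 20 °C; extract; then pyridinium p-toluenesulfonate (10 mol %), CH2Cl2, 20 °C
Reagents that add atoms: methyl (Z)-3-bromo-2-(bromomethyl)acrylate 14, Br/C=C(\CBr)C(=O)OC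
Why: Proposed new method: indium inserts into the allylic C–Br bond of 14 and the γ-bromoallylindium adds through its bromine-bearing carbon to the aldehyde chelated by the free α-hydroxyl (attack anti to the alkenyl group gives the 8,9-syn diol, while C7 is left as a mixture that step 12 erases), after which O8 closes the 8,12-lactone and is thereby told apart from O9; the closest known reactions are indium-mediated Barbier additions of 2-(bromomethyl)acrylates to unprotected α-hydroxy aldehydes in water and additions of γ-bromoallylindium reagents made from 1,3-dibromopropene.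

Step 11
Reactants: 16 (5R)-4-bromo-5-[(1S,2E,6E)-2-(1,3-dioxolan-2-yl)-1,8-dihydroxy-6-methylocta-2,6-dien-1-yl]-3-methylideneoxolan-2-one
Product: 17 (5R)-4-bromo-5-[(1S,2E,6E)-2-(1,3-dioxolan-2-yl)-1-hydroxy-6-methyl-8-oxoocta-2,6-dien-1-yl]-3-methylideneoxolan-2-one
Conditions: 2,2,6,6-tetramethylpiperidin-1-oxyl (0.1 equiv), PhI(OAc)2 (1.2 equiv), CH2Cl2, 20 °C
Reagents that add atoms: none
Why: The oxoammonium oxidation is selective for the primary allylic alcohol over the hindered secondary one and gives the C6 enal.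

Step 12
Reactants: 17 (5R)-4-bromo-5-[(1S,2E,6E)-2-(1,3-dioxolan-2-yl)-1-hydroxy-6-methyl-8-oxoocta-2,6-dien-1-yl]-3-methylideneoxolan-2-one
Product: 20 8β,9α-dihydroxy-14,14-(ethylenedioxy)germacra-1(10),4,11(13)-trien-12,6α-olide, via lactone-bound allylchromium dichloride 18 (not isolated), via 8,12-olide chromium alkoxide 19 (not isolated)
Conditions: CrCl2 (8 equiv), THF, 20 °C, 17 added by syringe pump (final 0.002 M); then 1,8-diazabicyclo[5.4.0]undec-7-ene (0.3 equiv), 0 °C; H2O
Reagents that add atoms: none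
Why: Proposed new method: CrCl2 reduces the allylic C–Br bond of either C7 epimer to one lactone-bound allylchromium of trivalent chromium (metal on C13, C7=C11 in the ring, hence E-type), which adds to the tethered enal through a chair transition state on the lactone face that carries the C9 tether (new C7–C6 bond cis to C8–C9) with the C5 alkenyl group equatorial (6,7-anti), so both new centres are set in the ring closure, and the amidine base then moves the acyl group from O8 to the new O6 alkoxide to give the trans 6α,12-lactone; the closest known reactions are Nozaki–Hiyama–Kishi-type allylations with 3-(bromomethyl)furan-2(5H)-ones, Barbier macrocyclisations to ten-membered germacranolides and base-mediated translactonisation of sesquiterpene lactones.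

Step 13
Reactants: 21 ethyl 2-(hydroxymethyl)acrylate
Product: 22 ethyl 2-{[(tert-butyldimethylsilyl)oxy]methyl}acrylate
Conditions: t-BuMe2SiCl, imidazole, CH2Cl2, 0 → 20 °C
Reagents that add atoms: tert-butyldimethylsilyl chloride, CC(C)(C)[Si](C)(C)Cl
Why: Standard silylation of the primary alcohol.

Step 14
Reactants: 22 ethyl 2-{[(tert-butyldimethylsilyl)oxy]methyl}acrylate
Product: 23 2-{[(tert-butyldimethylsilyl)oxy]methyl}acrylic acid
Conditions: LiOH, THF/H2O, 0 °C; 1 M HCl to pH 3
Reagents that add atoms: lithium hydroxide, [Li+].[OH-]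
Why: Saponification of the ethyl ester leaves the silyl ether intact at 0 °C.

Step 15
Reactants: 20 8β,9α-dihydroxy-14,14-(ethylenedioxy)germacra-1(10),4,11(13)-trien-12,6α-olide; 23 2-{[(tert-butyldimethylsilyl)oxy]methyl}acrylic acid
Product: 24 8-O-acyl derivative of 20 (O9–H free)
Conditions: 23 (1.1 equiv), N,N'-dicyclohexylcarbodiimide, 4-(dimethylamino)pyridine (0.1 equiv), CH2Cl2, −20 °C
Reagents that add atoms: 2-{[(tert-butyldimethylsilyl)oxy]methyl}acrylic acid 23, C=C(CO[Si](C)(C)C(C)(C)C)C(=O)O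
Why: Steglich esterification is expected at O8 because O9–H is flanked by the fully substituted C10 that carries the dioxolane, and C14 is still masked so O8–H cannot close a lactol.

Step 16
Reactants: 24 8-O-acyl derivative of 20
Product: 25 9-O-acetyl derivative of 24
Conditions: Ac2O, pyridine, 4-(dimethylamino)pyridine (cat.), CH2Cl2, 0 → 20 °C
Reagents that add atoms: acetic anhydride, CC(=O)OC(C)=O
Why: Acetylation of the one remaining hydroxyl with the small anhydride under nucleophilic catalysis.

Step 17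
Reactants: 25 9-O-acetyl derivative of 24
Product: 26 target CNP0177123.1
Conditions: AcOH/THF/H2O (3:1:1), 40 °C
Reagents that add atoms: water, O
Why: Mild acid hydrolysis cleaves the primary silyl ether and the enal dioxolane together while the esters, the lactone and the stereocentres are untouched.

## Compound list

1 | geranyl acetate | CC(C)=CCC/C(C)=C/COC(C)=O | starting material
2 | (E)-6-acetoxy-4-methylhex-4-enal | O=CCC/C(C)=C/COC(C)=O | intermediate
3 | (triphenylphosphoranylidene)acetaldehyde | O=CC=P(c1ccccc1)(c1ccccc1)c1ccccc1 | starting material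
4 | (2E,6E)-8-acetoxy-6-methylocta-2,6-dienal | O=C/C=C/CC/C(C)=C/COC(C)=O | intermediate
5 | (2Z,6E)-8-acetoxy-2-iodo-6-methylocta-2,6-dienal | O=C/C(I)=C/CC/C(C)=C/COC(C)=O | intermediate
6 | (2E,6Z)-7-(1,3-dioxolan-2-yl)-7-iodo-3-methylhepta-2,6-dien-1-yl acetate | CC(=O)OC/C=C(\C)CC/C=C(\I)C1OCCO1 | intermediate
7 | diethyl oxalate | CCOC(=O)C(=O)OCC | starting material
8 | alkenylmagnesium chloride from 6 (Mg in place of I, geometry retained) | CC(=O)OC/C=C(\C)CC/C=C(\[Mg]Cl)C1OCCO1 | intermediate
9 | ethyl (3Z,7E)-9-acetoxy-3-(1,3-dioxolan-2-yl)-7-methyl-2-oxonona-3,7-dienoate | CCOC(=O)C(=O)/C(=C\CC/C(C)=C/COC(C)=O)C1OCCO1 | intermediate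
10 | ethyl (2S,3E,7E)-9-acetoxy-3-(1,3-dioxolan-2-yl)-2-hydroxy-7-methylnona-3,7-dienoate | CCOC(=O)[C@@H](O)/C(=C\CC/C(C)=C/COC(C)=O)C1OCCO1 | intermediate
11 | (2S,3E,7E)-3-(1,3-dioxolan-2-yl)-2,9-dihydroxy-7-methylnona-3,7-dienal | O=C[C@@H](O)/C(=C\CC/C(C)=C/CO)C1OCCO1 | intermediate
12 | methyl 2-(bromomethyl)acrylate | C=C(CBr)C(=O)OC | starting material
13 | methyl 2,3-dibromo-2-(bromomethyl)propanoate | COC(=O)C(Br)(CBr)CBr | intermediate
14 | methyl (Z)-3-bromo-2-(bromomethyl)acrylate | Br/C=C(\CBr)C(=O)OC | intermediate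
15 | methyl (3RS,4R,5S,6E,10E)-3-bromo-6-(1,3-dioxolan-2-yl)-4,5,12-trihydroxy-10-methyl-2-methylidenedodeca-6,10-dienoate | COC(=O)C(=C)C(Br)[C@H](O)[C@@H](O)/C(=C\CC/C(C)=C/CO)C1OCCO1 | intermediate
16 | (5R)-4-bromo-5-[(1S,2E,6E)-2-(1,3-dioxolan-2-yl)-1,8-dihydroxy-6-methylocta-2,6-dien-1-yl]-3-methylideneoxolan-2-one, both C4 epimers (8R,9S in germacrane numbering) | C=C1C(=O)O[C@H]([C@@H](O)/C(=C\CC/C(C)=C/CO)C2OCCO2)C1Br | intermediate
17 | (5R)-4-bromo-5-[(1S,2E,6E)-2-(1,3-dioxolan-2-yl)-1-hydroxy-6-methyl-8-oxoocta-2,6-dien-1-yl]-3-methylideneoxolan-2-one, both C4 epimers | C=C1C(=O)O[C@H]([C@@H](O)/C(=C\CC/C(C)=C/C=O)C2OCCO2)C1Br | intermediate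
18 | dichloro{[5-substituted 2-oxo-2,5-dihydrofuran-3-yl]methyl}chromium from 17 (C8 and C9 unchanged) | Cl[Cr](Cl)CC1=C[C@@H]([C@@H](O)/C(=C\CC/C(C)=C/C=O)C2OCCO2)OC1=O | intermediate
19 | (6R,7S,8S,9S)-14,14-(ethylenedioxy)-6,9-dihydroxygermacra-1(10),4,11(13)-trien-12,8-olide, formed as its chromium alkoxide at O6 | O[C@@H]1/C=C(\C)CC/C=C(/C3OCCO3)[C@H](O)[C@H]2OC(=O)C(=C)[C@@H]12 | intermediate
20 | 8β,9α-dihydroxy-14,14-(ethylenedioxy)germacra-1(10),4,11(13)-trien-12,6α-olide; 6R,7R,8S,9S (7R by CIP only, same spatial arrangement as 7S in 26); C1=C10 ring-cis, C4=C5 E | O[C@H]1[C@H]2C(=C)C(=O)O[C@@H]2/C=C(\C)CC/C=C(/C3OCCO3)[C@@H]1O | intermediate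
21 | ethyl 2-(hydroxymethyl)acrylate | C=C(CO)C(=O)OCC | starting material
22 | ethyl 2-{[(tert-butyldimethylsilyl)oxy]methyl}acrylate | C=C(CO[Si](C)(C)C(C)(C)C)C(=O)OCC | intermediate
23 | 2-{[(tert-butyldimethylsilyl)oxy]methyl}acrylic acid | C=C(CO[Si](C)(C)C(C)(C)C)C(=O)O | intermediate
24 | (6R,7S,8S,9S)-8-O-(2-{[(tert-butyldimethylsilyl)oxy]methyl}acryloyl) derivative of 20, O9–H free | C=C(CO[Si](C)(C)C(C)(C)C)C(=O)O[C@H]1[C@H]2C(=C)C(=O)O[C@@H]2/C=C(\C)CC/C=C(/C3OCCO3)[C@@H]1O | intermediate
25 | (6R,7S,8S,9S)-9-O-acetyl derivative of 24 | C=C(CO[Si](C)(C)C(C)(C)C)C(=O)O[C@H]1[C@H]2C(=C)C(=O)O[C@@H]2/C=C(\C)CC/C=C(/C3OCCO3)[C@@H]1OC(C)=O | intermediate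
26 | CNP0177123.1: (6R,7S,8S,9S)-9-acetoxy-8-[2-(hydroxymethyl)acryloyloxy]-14-oxogermacra-1(10),4,11(13)-trien-12,6-olide | C=C(CO)C(=O)O[C@H]1[C@H]2C(=C)C(=O)O[C@@H]2/C=C(\C)CC/C=C(/C=O)[C@@H]1OC(C)=O | target

## Step count and weak points

Total step count: 17. Longest linear sequence: 13 steps (1–7, 10–12, 15–17, from geranyl acetate 1 to 26).

The three steps most likely to fail are 12, 10 and 15.

Step 12 (ring closure with lactone transposition). The risks are bond formation at C7 on the face away from the C9 tether, poor control at C6, or an acyl shift that stalls. The fallback closes the ring from the open-chain ester, so that the 6,12-lactone forms directly and the stereochemistry rests on macrocyclic control of an acyclic allylchromium. It sets out from adduct 15, which is worked up without acid and isolated. Its three hydroxyls are silylated with Et3SiOTf and 2,6-lutidine to give the tris(triethylsilyl) ether F1. Swern oxidation converts only the primary allylic silyl ether into the enal F2. CrCl2 in dilute THF then effects an intramolecular 2-(methoxycarbonyl)allylation with spontaneous lactonisation of the C6 alkoxide to the 8,9-bis(triethylsilyl) ether F3. HF·pyridine removes both silyl groups and the route is rejoined at 20.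

Step 10 (indium coupling). The risks are the unprotected α-hydroxy aldehyde, reduction or elimination at the second C–Br bond, and modest syn selectivity.

Step 15 (acylation of one of two secondary hydroxyls). If O8 and O9 are not differentiated, O9 is blocked before the ring closure. The fallback sets out from 17, which is converted with 4-methoxybenzyl trichloroacetimidate into the 9-O-(4-methoxybenzyl) ether F4. The CrCl2 and amidine operation of step 12 then gives the mono-alcohol F5, whose only free hydroxyl is O8. Esterification with 23 gives the 8-O-acyl-9-O-(4-methoxybenzyl) compound F6. Buffered DDQ removes the benzyl ether and the route is rejoined at 24.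

## Further compounds

F1 | step 12 | tris(triethylsilyl) ether of open-chain adduct 15 | COC(=O)C(=C)C(Br)[C@H](O[Si](CC)(CC)CC)[C@@H](O[Si](CC)(CC)CC)/C(=C\CC/C(C)=C/CO[Si](CC)(CC)CC)C1OCCO1
F2 | step 12 | C6 enal from F1 with O8 and O9 as triethylsilyl ethers | COC(=O)C(=C)C(Br)[C@H](O[Si](CC)(CC)CC)[C@@H](O[Si](CC)(CC)CC)/C(=C\CC/C(C)=C/C=O)C1OCCO1
F3 | step 12 | 8,9-bis-O-(triethylsilyl) ether of 20 | CC[Si](CC)(CC)O[C@H]1[C@H]2C(=C)C(=O)O[C@@H]2/C=C(\C)CC/C=C(/C3OCCO3)[C@@H]1O[Si](CC)(CC)CC
F4 | step 15 | 9-O-(4-methoxybenzyl) ether of bromolactone enal 17 | C=C1C(=O)O[C@H]([C@@H](OCc2ccc(OC)cc2)/C(=C\CC/C(C)=C/C=O)C2OCCO2)C1Br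
F5 | step 15 | 9-O-(4-methoxybenzyl) ether of 20 | O[C@H]1[C@H]2C(=C)C(=O)O[C@@H]2/C=C(\C)CC/C=C(/C3OCCO3)[C@@H]1OCc1ccc(OC)cc1
F6 | step 15 | 9-O-(4-methoxybenzyl) ether of 24 | C=C(CO[Si](C)(C)C(C)(C)C)C(=O)O[C@H]1[C@H]2C(=C)C(=O)O[C@@H]2/C=C(\C)CC/C=C(/C3OCCO3)[C@@H]1OCc1ccc(OC)cc1
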